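3 questions stand here, and they come down to two: how many chains does a flask begin, and how much free monomer enters them?

| flask | free monomer | transfer agent | initiator | time |
|---|---|---|---|---|
| west | 0.25 M | 2.50 mM | 12 mM | 8.0 d |
| south | 0.25 M | 2.50 mM | 12 mM | 12 d |

- which of the two ends with the longer chains by the average number of monomer units in a chain (chains begun, living or dead) ("neither" if they lie within 10%) (west / south / neither)
- average number of monomer units in a chain (chains begun, living or dead) at the end, west
- average number of monomer units in a chain (chains begun, living or dead) at the end, south

- two of one species on the left: rate k times its square, two consumed each time
- the average divides the monomer in chains by the number of chains begun, living and dead together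
- run time (west): 8.0 d

    free monomer + living end → monomer in chains + living end, rate k1*[living end]*[free monomer] (k1 = 0.0015 /M/s)
    free monomer + initiator → living end + monomer in chains (k2 = 5.5 × 10⁻⁴ /M/s)
    2 initiator → spent initiator (k3 = 0.010 /M/s)
    living end + transfer agent → dead chain (k4 = 0.0014 /M/s)

The zero of my scale is the even case. West and south have the same charges, so I expect the same chains begun, and they differ in end time. The length is monomer in chains over chains begun.

Initiator either starts a chain or destroys itself, and at the start in west the first path runs at 0.57 of the second. I hold free monomer at its charge, because the first half-life of initiator by self-loss, 1.16 h, is shorter than the 10.7 h free monomer would need with the whole initiator charge as living ends. Dividing the two rates and integrating gives b·ln(1 + initiator charge/b), where b is the starting constant times free monomer over twice the self-loss constant, here 6.88 mM. That is my carried quantity, the chains begun: 6.94 mM, the initiator charge times what the trade calls its efficiency. Full use of free monomer gives a length of 36.0.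

Now I turn the question round. For south to win with equal chains begun, west must keep about 10% of its free monomer at its end. Transfer agent can remove 2.50 mM of living ends at most, so once my chains are begun, living ends stand at 4.44 mM or more, and free monomer falls pseudo-first-order on them. With living ends taken at that level for the whole 8.0 d, I estimate that west keeps about 0.998%, which is less than the margin. I commit to neither.

The forecast says neither, with 36.3 for west (34.5 to 38) and 36.5 for south (34.7 to 38.2), holding that “that count is fixed long before either end time”.

The simulation gives neither, with 36.1 for west and 36.3 for south, and west keeps 0.66% of its free monomer. The neighbouring flask is west with 0.10 M of free monomer. There b is 2.75 mM, so I reckon 4.62 mM of chains begun. With 5.6% of its free monomer left, that neighbour comes to a length of 20.4. Its living ends and dead chains together stand at 4.53 mM, and its simulated length is 20.8.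

The constants were set for the occasion; the flask was simulated.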